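**Plan** (atom numbers: C1 lactone carbonyl, C2, C3 = CH–O–O, C4 = C(Me)–O(lactone), C5, C6 = C(Me)–O–O, C7–C16 side chain)
1. Retrosynthesis cuts, in order: C13=C14 (Horner–Wadsworth–Emmons), a helper hydroxyl on C7, the O–C6 bond of the 1,2-dioxane ring, the C3–O bond (peroxide addition to an enal), C2=C3 (Wittig), C4–C5 (enolate alkylation), C6=C7 (Wittig).
2. Forward: a C5–C14 epoxy triflate is joined to a lactic acid dioxolanone at C4–C5, C1–C2 are added, the peroxide is set on C3, the γ-lactone ring is closed first, the 1,2-dioxane ring second, and the phenyldiene end is attached last.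
3. Enabling feature: the secondary hydroperoxide on C3 of the γ-lactone ring lies 1,4 to the fully substituted C6. C6 is offered as the tertiary carbon of a C6–C7 epoxide on the C5 arm cis to the hydroperoxide, so closing O–C6 is a 6-exo epoxide opening with inversion.
4. Stereochemistry: C4 from (S)-lactic acid by self-regeneration of stereocentres; C6 from Sharpless epoxidation followed by inversion in the ring closure; C3 from catalyst-controlled peroxidation. The epoxide oxygen left on C7 is a helper and is removed by radical deoxygenation.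

Key step: step 12

Remark: the (R)-diarylprolinol silyl ether is assumed to shield the same enal face as in its known epoxidations of enals (the (S)-catalyst would be used if the sense proved opposite), and 2-methoxypropan-2-yl hydroperoxide is assumed to add like other tertiary alkyl hydroperoxides.

Step 1
Reactants: 1 oct-7-enal; 2 ethyl 2-(triphenyl-λ5-phosphanylidene)propanoate
Product: 3 ethyl (2E)-2-methyldeca-2,9-dienoate
Conditions: CH2Cl2, rt
Reagents that add atoms: none
Why: Wittig olefination with a stabilised α-branched ylide should give the (E)-trisubstituted enoate because oxaphosphetane formation is reversible for stabilised ylides and the more stable trans arrangement wins.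

Step 2
Reactants: 3 ethyl (2E)-2-methyldeca-2,9-dienoate
Product: 4 (2E)-2-methyldeca-2,9-dien-1-ol
Conditions: i-Bu2AlH (2.2 equiv), CH2Cl2, −78 °C
Reagents that add atoms: none
Why: i-Bu2AlH reduces the conjugated ester by 1,2-hydride delivery to the allylic alcohol and leaves both C=C bonds untouched.

Step 3
Reactants: 4 (2E)-2-methyldeca-2,9-dien-1-ol
Product: 5 [(2S,3S)-3-(hept-6-en-1-yl)-2-methyloxiran-2-yl]methanol
Conditions: Ti(OiPr)4 (10 mol%), L-(+)-diethyl tartrate (12 mol%), t-BuOOH, 4 Å molecular sieves, CH2Cl2, −20 °C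
Reagents that add atoms: tert-butyl hydroperoxide, CC(C)(C)OO
Why: Sharpless asymmetric epoxidation of the (E)-trisubstituted allylic alcohol with the L-(+)-tartrate catalyst should deliver oxygen to one alkene face and set both epoxide carbons as (2S,3S), while the terminal alkene, which carries no allylic hydroxyl, is not epoxidised.

Step 4
Reactants: 5 [(2S,3S)-3-(hept-6-en-1-yl)-2-methyloxiran-2-yl]methanol
Product: 6 [(2S,3S)-3-(hept-6-en-1-yl)-2-methyloxiran-2-yl]methyl trifluoromethanesulfonate
Conditions: Tf2O, 2,6-lutidine, CH2Cl2, −78 °C; used crude at once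
Reagents that add atoms: trifluoromethanesulfonic anhydride, O=S(=O)(OS(=O)(=O)C(F)(F)F)C(F)(F)F
Why: Sulfonylation of the primary alcohol at low temperature should give the oxiranylmethyl triflate, the most reactive electrophile for the hindered SN2 step that follows, without touching the epoxide stereocentres.

Step 5
Reactants: 7 (S)-lactic acid; 8 pivalaldehyde (2,2-dimethylpropanal)
Product: 9 (2S,5S)-2-tert-butyl-5-methyl-1,3-dioxolan-4-one (cis isomer)
Conditions: TsOH·H2O (cat.), H2SO4 (cat.), pentane, reflux, water separator; crystallisation at −78 °C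
Reagents that add atoms: none
Why: Acid-catalysed acetalisation with azeotropic removal of water (the dioxolanone of the self-regeneration-of-stereocentres method) should give mainly the cis acetal, which crystallises, so the lactic acid centre is stored in the new acetal carbon.

Step 6
Reactants: 9 (2S,5S)-2-tert-butyl-5-methyl-1,3-dioxolan-4-one; 6 [(2S,3S)-3-(hept-6-en-1-yl)-2-methyloxiran-2-yl]methyl trifluoromethanesulfonate
Product: 11 (2S,5R)-2-tert-butyl-5-{[(2S,3S)-3-(hept-6-en-1-yl)-2-methyloxiran-2-yl]methyl}-5-methyl-1,3-dioxolan-4-one, via lithium enolate 10 (not isolated)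
Conditions: LiN(i-Pr)2, THF, −78 °C; then 6, DMPU, −78 to −40 °C
Reagents that add atoms: none
Why: Enolate alkylation by self-regeneration of stereocentres should take place on the face anti to the tert-butyl group, so the acetal carbon sets the quaternary centre (later C4) with overall replacement of H by C5 with retention, and the triflate is displaced directly in an SN2 reaction because the trisubstituted epoxide offers no unhindered carbon.

Step 7
Reactants: 11 (2S,5R)-2-tert-butyl-5-{[(2S,3S)-3-(hept-6-en-1-yl)-2-methyloxiran-2-yl]methyl}-5-methyl-1,3-dioxolan-4-one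
Product: 12 (2S,5R)-2-tert-butyl-5-{[(2S,3S)-3-(hept-6-en-1-yl)-2-methyloxiran-2-yl]methyl}-5-methyl-1,3-dioxolan-4-ol (both epimers at the lactol carbon)
Conditions: i-Bu2AlH (1.1 equiv), CH2Cl2, −78 °C
Reagents that add atoms: none
Why: Partial reduction of the lactone-type carbonyl with i-Bu2AlH at −78 °C should stop at the lactol because the aluminium hemiacetal is stable until work-up, and the epoxide and alkene are inert at this temperature.

Step 8
Reactants: 12 the dioxolane lactol; 13 (triphenyl-λ5-phosphanylidene)acetaldehyde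
Product: 14 (2E,4R)-5-[(2S,3S)-3-(hept-6-en-1-yl)-2-methyloxiran-2-yl]-4-hydroxy-4-methylpent-2-enal
Conditions: 13 (2.2 equiv), PhMe, 80 °C
Reagents that add atoms: none
Why: Wittig olefination of the lactol through its open hydroxy aldehyde form with the stabilised formyl ylide should give the (E)-enal, and the hemiacetal link to pivalaldehyde falls apart to free the tertiary C4 hydroxyl.

Step 9
Reactants: 15 2,3-dimethylbut-2-ene
Product: 16 2-methoxypropan-2-yl hydroperoxide
Conditions: O3, MeOH/CH2Cl2, −78 °C; kept cold and used as a solution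
Reagents that add atoms: ozone, O=[O+][O-]; methanol, CO
Why: Ozonolysis in methanol follows the Criegee mechanism, and methanol should trap the acetone carbonyl oxide as the α-methoxy hydroperoxide, an acid-labile mono-protected form of H2O2.

Step 10
Reactants: 14 (2E,4R)-5-[(2S,3S)-3-(hept-6-en-1-yl)-2-methyloxiran-2-yl]-4-hydroxy-4-methylpent-2-enal; 16 2-methoxypropan-2-yl hydroperoxide
Product: 18 (4R,5R)-5-{[(2S,3S)-3-(hept-6-en-1-yl)-2-methyloxiran-2-yl]methyl}-4-[(2-methoxypropan-2-yl)peroxy]-5-methyloxolan-2-ol (both anomers), via open-chain peroxy aldehyde 17 (not isolated)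
Conditions: (R)-2-{bis[3,5-bis(trifluoromethyl)phenyl][(trimethylsilyl)oxy]methyl}pyrrolidine (20 mol%), 16 (2 equiv), PhMe, 0 °C
Reagents that add atoms: none
Why: Iminium-catalysed enantioselective oxa-Michael addition of a hydroperoxide to an enal (asymmetric peroxidation under diarylprolinol silyl ether catalysis) should bring the peroxide to the β-carbon C3 on the face left open by the bulky diaryl(silyloxy)methyl group, which sets C3 as R, and the C4 hydroxyl should then trap the aldehyde as the five-membered lactol so that retro-addition and epoxide formation are held back.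

Step 11
Reactants: 18 the peroxy lactol
Product: 19 (4R,5R)-5-{[(2S,3S)-3-(hept-6-en-1-yl)-2-methyloxiran-2-yl]methyl}-4-[(2-methoxypropan-2-yl)peroxy]-5-methyloxolan-2-one
Conditions: Pr4N[RuO4] (5 mol%), N-methylmorpholine N-oxide, 4 Å molecular sieves, CH2Cl2, rt
Reagents that add atoms: none
Why: Ley–Griffith oxidation of the lactol should give the γ-lactone under neutral conditions, which spare the acid-labile peroxyketal, the epoxide and the terminal alkene.

Step 12
Reactants: 19 (4R,5R)-5-{[(2S,3S)-3-(hept-6-en-1-yl)-2-methyloxiran-2-yl]methyl}-4-[(2-methoxypropan-2-yl)peroxy]-5-methyloxolan-2-one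
Product: 21 (3R,4aR,7aR)-3-[(1S)-1-hydroxyoct-7-en-1-yl]-3,4a-dimethyltetrahydrofuro[3,2-c][1,2]dioxin-6(3H)-one (cis-fused 1,2-dioxane–γ-lactone), via free hydroperoxide 20 (not isolated)
Conditions: camphorsulfonic acid (10 mol%), MeOH (3 equiv), CH2Cl2, 0 °C to rt
Reagents that add atoms: none
Why: Acid-catalysed methanolysis of the peroxyketal frees the C3 hydroperoxide 20, whose terminal oxygen then opens the protonated C6–C7 epoxide at the tertiary carbon C6 in an SN2-like displacement with a loose, cation-like transition state. The closest known reaction type is the acid-promoted intramolecular opening of epoxides by hydroperoxides to 1,2-dioxanes, together with the opening of epoxides and oxetanes by H2O2 with inversion at a tertiary carbon. The 1,2-dioxane ring closes in the 6-exo-tet mode, the O–C6 bond forming anti to the breaking C6–O(epoxide) bond. The only new stereocentre, C6, arises by inversion of the (S)-configured epoxide carbon made in step 3, which puts the peroxide oxygen, the methyl group and the chain as in the target, while C7 keeps the former epoxide oxygen as a helper hydroxyl that steps 13 and 14 remove. The step needs attack at C6 and not at C7, and a cis ring fusion: the first is secured by the tertiary carbon carrying most of the positive charge and by the 6-exo over 7-endo preference, the second by the cis placement of the hydroperoxide and the C5 arm on the lactone ring fixed in steps 6 and 10. Methanol is kept to a few equivalents so that it cannot compete with the tethered nucleophile, and the lactone carbonyl oxygen, held anti to C4 by the ring, cannot reach C6.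

Step 13
Reactants: 21 the dioxane alcohol
Product: 22 O-{(1S)-1-[(3R,4aR,7aR)-3,4a-dimethyl-6-oxohexahydrofuro[3,2-c][1,2]dioxin-3-yl]oct-7-en-1-yl} 1H-imidazole-1-carbothioate
Conditions: 1,1′-thiocarbonyldiimidazole (3 equiv), DMAP (cat.), ClCH2CH2Cl, 60 °C
Reagents that add atoms: 1,1′-thiocarbonyldiimidazole, S=C(n1ccnc1)n1ccnc1
Why: Acylation of the hindered secondary alcohol with thiocarbonyldiimidazole under nucleophilic catalysis should give the thiocarbonyl ester needed for Barton–McCombie deoxygenation, and the imidazole set free is too weak a base to open the peroxy lactone irreversibly.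

Step 14
Reactants: 22 the thiocarbonyl imidazolide
Product: 23 (3S,4aR,7aR)-3,4a-dimethyl-3-(oct-7-en-1-yl)tetrahydrofuro[3,2-c][1,2]dioxin-6(3H)-one
Conditions: Bu3SnH (3 equiv, 0.5 M), (PhSe)2 (10 mol%), Et3B (cat.), air, PhMe, 0 °C to rt
Reagents that add atoms: none
Why: Barton–McCombie deoxygenation proceeds by stannyl radical addition to C=S and β-scission to the C7 radical, and benzeneselenol formed in situ from (PhSe)2 should transfer hydrogen to this radical faster than it can attack the neighbouring O–O bond.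

Step 15
Reactants: 23 the oct-7-enyl peroxy lactone
Product: 25 7-[(3S,4aR,7aR)-3,4a-dimethyl-6-oxohexahydrofuro[3,2-c][1,2]dioxin-3-yl]heptanal, via ozonide 24 (not isolated)
Conditions: O3, CH2Cl2, −78 °C; then Me2S, −78 °C to rt
Reagents that add atoms: ozone, O=[O+][O-]
Why: Ozonolysis with reductive work-up should cleave the only C=C bond to the aldehyde, since a saturated dialkyl peroxide and a lactone are inert to ozone and to Me2S.

Step 16
Reactants: 25 the peroxy lactone aldehyde; 26 diethyl [(2E)-3-phenylprop-2-en-1-yl]phosphonate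
Product: 28 plakortolide Q [(3S,4aR,7aR)-3,4a-dimethyl-3-[(7E,9E)-10-phenyldeca-7,9-dien-1-yl]tetrahydrofuro[3,2-c][1,2]dioxin-6(3H)-one], via lithiated phosphonate 27 (not isolated)
Conditions: 26 (1.3 equiv), LiN(SiMe3)2 (1.25 equiv), THF, −78 °C; then 25, −78 °C to rt
Reagents that add atoms: none
Why: Horner–Wadsworth–Emmons olefination with the anion of an allylic phosphonate should form the new C13=C14 bond with E geometry while the cinnamyl double bond keeps its E geometry, and addition to the aldehyde at −78 °C should be faster than deprotonation of the lactone.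

**Compound list**
1 | oct-7-enal | C=CCCCCCC=O | starting material
2 | ethyl 2-(triphenyl-λ5-phosphanylidene)propanoate | CCOC(=O)C(C)=P(c1ccccc1)(c1ccccc1)c1ccccc1 | starting material
3 | ethyl (2E)-2-methyldeca-2,9-dienoate | CCOC(=O)/C(C)=C/CCCCCC=C | intermediate
4 | (2E)-2-methyldeca-2,9-dien-1-ol | OC/C(C)=C/CCCCCC=C | intermediate
5 | [(2S,3S)-3-(hept-6-en-1-yl)-2-methyloxiran-2-yl]methanol | C[C@@]1([C@@H](O1)CCCCCC=C)CO | intermediate
6 | [(2S,3S)-3-(hept-6-en-1-yl)-2-methyloxiran-2-yl]methyl trifluoromethanesulfonate | C[C@@]1([C@@H](O1)CCCCCC=C)COS(=O)(=O)C(F)(F)F | intermediate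
7 | (S)-lactic acid | C[C@H](O)C(=O)O | starting material
8 | pivalaldehyde (2,2-dimethylpropanal) | CC(C)(C)C=O | starting material
9 | (2S,5S)-2-tert-butyl-5-methyl-1,3-dioxolan-4-one | C[C@@H]1O[C@H](C(C)(C)C)OC1=O | intermediate
10 | lithium (2S)-2-tert-butyl-5-methyl-1,3-dioxol-4-olate (enolate of 9) | CC1=C([O-])O[C@@H](C(C)(C)C)O1.[Li+] | intermediate
11 | (2S,5R)-2-tert-butyl-5-{[(2S,3S)-3-(hept-6-en-1-yl)-2-methyloxiran-2-yl]methyl}-5-methyl-1,3-dioxolan-4-one | C[C@]1(C[C@]2(C)O[C@H]2CCCCCC=C)O[C@H](C(C)(C)C)OC1=O | intermediate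
12 | (2S,5R)-2-tert-butyl-5-{[(2S,3S)-3-(hept-6-en-1-yl)-2-methyloxiran-2-yl]methyl}-5-methyl-1,3-dioxolan-4-ol | C[C@]1(C[C@]2(C)O[C@H]2CCCCCC=C)O[C@H](C(C)(C)C)OC1O | intermediate
13 | (triphenyl-λ5-phosphanylidene)acetaldehyde | O=CC=P(c1ccccc1)(c1ccccc1)c1ccccc1 | starting material
14 | (2E,4R)-5-[(2S,3S)-3-(hept-6-en-1-yl)-2-methyloxiran-2-yl]-4-hydroxy-4-methylpent-2-enal | O=C/C=C/[C@](C)(O)C[C@]1(C)O[C@H]1CCCCCC=C | intermediate
15 | 2,3-dimethylbut-2-ene | CC(C)=C(C)C | starting material
16 | 2-methoxypropan-2-yl hydroperoxide | COC(C)(C)OO | intermediate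
17 | (3R,4R)-5-[(2S,3S)-3-(hept-6-en-1-yl)-2-methyloxiran-2-yl]-4-hydroxy-3-[(2-methoxypropan-2-yl)peroxy]-4-methylpentanal | O=CC[C@@H](OOC(C)(C)OC)[C@](C)(O)C[C@]1(C)O[C@H]1CCCCCC=C | intermediate
18 | (4R,5R)-5-{[(2S,3S)-3-(hept-6-en-1-yl)-2-methyloxiran-2-yl]methyl}-4-[(2-methoxypropan-2-yl)peroxy]-5-methyloxolan-2-ol | C[C@@]1([C@@H](O1)CCCCCC=C)C[C@@]2(C)OC(O)C[C@H]2OOC(C)(C)OC | intermediate
19 | (4R,5R)-5-{[(2S,3S)-3-(hept-6-en-1-yl)-2-methyloxiran-2-yl]methyl}-4-[(2-methoxypropan-2-yl)peroxy]-5-methyloxolan-2-one | C[C@@]1([C@@H](O1)CCCCCC=C)C[C@@]2(C)OC(=O)C[C@H]2OOC(C)(C)OC | intermediate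
20 | (4R,5R)-5-{[(2S,3S)-3-(hept-6-en-1-yl)-2-methyloxiran-2-yl]methyl}-4-hydroperoxy-5-methyloxolan-2-one | C[C@@]1([C@@H](O1)CCCCCC=C)C[C@@]2(C)OC(=O)C[C@H]2OO | intermediate
21 | (3R,4aR,7aR)-3-[(1S)-1-hydroxyoct-7-en-1-yl]-3,4a-dimethyltetrahydrofuro[3,2-c][1,2]dioxin-6(3H)-one | C[C@]1([C@@H](O)CCCCCC=C)C[C@@]2(C)OC(=O)C[C@H]2OO1 | intermediate
22 | O-{(1S)-1-[(3R,4aR,7aR)-3,4a-dimethyl-6-oxohexahydrofuro[3,2-c][1,2]dioxin-3-yl]oct-7-en-1-yl} 1H-imidazole-1-carbothioate | C[C@]1([C@@H](OC(=S)n3ccnc3)CCCCCC=C)C[C@@]2(C)OC(=O)C[C@H]2OO1 | intermediate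
23 | (3S,4aR,7aR)-3,4a-dimethyl-3-(oct-7-en-1-yl)tetrahydrofuro[3,2-c][1,2]dioxin-6(3H)-one | C[C@]1(CCCCCCC=C)C[C@@]2(C)OC(=O)C[C@H]2OO1 | intermediate
24 | (3S,4aR,7aR)-3,4a-dimethyl-3-[6-(1,2,4-trioxolan-3-yl)hexyl]tetrahydrofuro[3,2-c][1,2]dioxin-6(3H)-one (ozonide) | C[C@]1(CCCCCCC3OCOO3)C[C@@]2(C)OC(=O)C[C@H]2OO1 | intermediate
25 | 7-[(3S,4aR,7aR)-3,4a-dimethyl-6-oxohexahydrofuro[3,2-c][1,2]dioxin-3-yl]heptanal | C[C@]1(CCCCCCC=O)C[C@@]2(C)OC(=O)C[C@H]2OO1 | intermediate
26 | diethyl [(2E)-3-phenylprop-2-en-1-yl]phosphonate | CCOP(=O)(OCC)C/C=C/c1ccccc1 | starting material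
27 | lithium salt of the α-carbanion of 26 | CCOP(=O)(OCC)[CH-]/C=C/c1ccccc1.[Li+] | intermediate
28 | plakortolide Q, (3S,4aR,7aR)-3,4a-dimethyl-3-[(7E,9E)-10-phenyldeca-7,9-dien-1-yl]tetrahydrofuro[3,2-c][1,2]dioxin-6(3H)-one | C[C@]1(CCCCCC/C=C/C=C/c2ccccc2)C[C@@]2(C)OC(=O)C[C@H]2OO1 | target

**Step count and risks**

Total steps: 16. Longest linear sequence: 14 steps (steps 1–4, 6–8 and 10–16).

Steps most likely to fail:

Step 10 (asymmetric peroxidation). The addition may stall at the β-carbon, which sits next to the quaternary C4. The peroxy enamine may collapse to the epoxy aldehyde, or the neighbouring stereocentre may erode facial control by the catalyst. The fallback sets out from 12 and comes back at 21: the peroxide is brought in at C6 and the dioxane ring is closed at C3 instead. Still–Gennari olefination of lactol 12 [methyl bis(2,2,2-trifluoroethyl)phosphonoacetate, KN(SiMe3)2, 18-crown-6, THF, −78 °C] should give methyl (2Z,4R)-5-[(2S,3S)-3-(hept-6-en-1-yl)-2-methyloxiran-2-yl]-4-hydroxy-4-methylpent-2-enoate F1. This lactonises on work-up to (5R)-5-{[(2S,3S)-3-(hept-6-en-1-yl)-2-methyloxiran-2-yl]methyl}-5-methylfuran-2(5H)-one F2. Perhydrolysis of the epoxide with ethereal H2O2 and H3PMo12O40 (cat.) should open it at the tertiary carbon with inversion to give (5R)-5-[(2R,3S)-2-hydroperoxy-3-hydroxy-2-methyldec-9-en-1-yl]-5-methylfuran-2(5H)-one F3. Et2NH in CF3CH2OH should then close the ring by intramolecular oxa-Michael addition of the hydroperoxide to the butenolide, which can only give the cis-fused 21.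

Step 14 (radical deoxygenation next to the peroxide). The C7 radical may attack the adjacent O–O bond, with ring cleavage to an epoxide, before hydrogen transfer. The fallback sets out from 11 and comes back at 23: the helper oxygen is removed before any peroxide is present.
- LiAlH4 (THF, 0 °C to rt) should reduce the dioxolanone and open the epoxide at C7 to give (2R,4R)-2,4-dimethyldodec-11-ene-1,2,4-triol F4.
- TEMPO/PhI(OAc)2 should oxidise only the primary alcohol, to (2R,4R)-2,4-dihydroxy-2,4-dimethyldodec-11-enal F5.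
- Wittig reaction with 13 should give (2E,4R,6R)-4,6-dihydroxy-4,6-dimethyltetradeca-2,13-dienal F6.
- Peroxidation with 16 as in step 10 should give, through (3R,4R,6R)-4,6-dihydroxy-3-[(2-methoxypropan-2-yl)peroxy]-4,6-dimethyltetradec-13-enal F7, the lactol (4R,5R)-5-[(2R)-2-hydroxy-2-methyldec-9-en-1-yl]-4-[(2-methoxypropan-2-yl)peroxy]-5-methyloxolan-2-ol F8.
- Oxidation as in step 11 should give (4R,5R)-5-[(2R)-2-hydroxy-2-methyldec-9-en-1-yl]-4-[(2-methoxypropan-2-yl)peroxy]-5-methyloxolan-2-one F9.
- Camphorsulfonic acid/MeOH should free (4R,5R)-4-hydroperoxy-5-[(2R)-2-hydroxy-2-methyldec-9-en-1-yl]-5-methyloxolan-2-one F10.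
- BF3·OEt2 in CH2Cl2 should then close the dioxane by acid-catalysed substitution of the tertiary alcohol by the hydroperoxide (the classical acid condensation), which returns to 23.
- This closure passes through a tertiary cation, so the C6 epimer is expected alongside and would be removed by chromatography.

Step 6 (alkylation with the epoxy triflate). SN2 attack at a primary carbon flanked by a fully substituted epoxide carbon may be too slow against thermal decay of the enolate, and the triflate may decompose. The fallback sets out from 4 (with enolate 10 made from 9 as before) and comes back at 11. Appel bromination of 4 (CBr4, PPh3, CH2Cl2, 0 °C) should give (2E)-1-bromo-2-methyldeca-2,9-diene F11. Alkylation of 10 with this allylic bromide, a standard electrophile for this enolate, should give (2S,5R)-2-tert-butyl-5-methyl-5-[(2E)-2-methyldeca-2,9-dien-1-yl]-1,3-dioxolan-4-one F12. Shi epoxidation with the enantiomer of the D-fructose-derived ketone catalyst (KHSO5, K2CO3 buffer, MeCN/dimethoxymethane/H2O, 0 °C) should epoxidise the trisubstituted alkene in preference to the terminal one, with reagent control of the face, and return to 11.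

**Further compounds**
F1 | step 10 | methyl (2Z,4R)-5-[(2S,3S)-3-(hept-6-en-1-yl)-2-methyloxiran-2-yl]-4-hydroxy-4-methylpent-2-enoate | COC(=O)/C=C\[C@](C)(O)C[C@]1(C)O[C@H]1CCCCCC=C
F2 | step 10 | (5R)-5-{[(2S,3S)-3-(hept-6-en-1-yl)-2-methyloxiran-2-yl]methyl}-5-methylfuran-2(5H)-one | O=C1C=C[C@](C)(O1)C[C@]2(C)O[C@H]2CCCCCC=C
F3 | step 10 | (5R)-5-[(2R,3S)-2-hydroperoxy-3-hydroxy-2-methyldec-9-en-1-yl]-5-methylfuran-2(5H)-one | C[C@](OO)([C@@H](O)CCCCCC=C)C[C@@]1(C)OC(=O)C=C1
F4 | step 14 | (2R,4R)-2,4-dimethyldodec-11-ene-1,2,4-triol | OC[C@](C)(O)C[C@](C)(O)CCCCCCC=C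
F5 | step 14 | (2R,4R)-2,4-dihydroxy-2,4-dimethyldodec-11-enal | O=C[C@](C)(O)C[C@](C)(O)CCCCCCC=C
F6 | step 14 | (2E,4R,6R)-4,6-dihydroxy-4,6-dimethyltetradeca-2,13-dienal | O=C/C=C/[C@](C)(O)C[C@](C)(O)CCCCCCC=C
F7 | step 14 | (3R,4R,6R)-4,6-dihydroxy-3-[(2-methoxypropan-2-yl)peroxy]-4,6-dimethyltetradec-13-enal | O=CC[C@@H](OOC(C)(C)OC)[C@](C)(O)C[C@](C)(O)CCCCCCC=C
F8 | step 14 | (4R,5R)-5-[(2R)-2-hydroxy-2-methyldec-9-en-1-yl]-4-[(2-methoxypropan-2-yl)peroxy]-5-methyloxolan-2-ol | C[C@@](O)(CCCCCCC=C)C[C@@]1(C)OC(O)C[C@H]1OOC(C)(C)OC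
F9 | step 14 | (4R,5R)-5-[(2R)-2-hydroxy-2-methyldec-9-en-1-yl]-4-[(2-methoxypropan-2-yl)peroxy]-5-methyloxolan-2-one | C[C@@](O)(CCCCCCC=C)C[C@@]1(C)OC(=O)C[C@H]1OOC(C)(C)OC
F10 | step 14 | (4R,5R)-4-hydroperoxy-5-[(2R)-2-hydroxy-2-methyldec-9-en-1-yl]-5-methyloxolan-2-one | C[C@@](O)(CCCCCCC=C)C[C@@]1(C)OC(=O)C[C@H]1OO
F11 | step 6 | (2E)-1-bromo-2-methyldeca-2,9-diene | BrC/C(C)=C/CCCCCC=C
F12 | step 6 | (2S,5R)-2-tert-butyl-5-methyl-5-[(2E)-2-methyldeca-2,9-dien-1-yl]-1,3-dioxolan-4-one | C[C@]1(C/C(C)=C/CCCCCC=C)O[C@H](C(C)(C)C)OC1=O
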